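**Retrosynthetic overview**
1. Target 21 ⇐ bicyclic alcohol 17 by two end-game operations: DMAP-free angeloylation of O3, then desilylation of O18.
2. 17 ⇐ open-chain oxirane 16 in one cationic cascade (C4–C5, then C9–C10): ring A closes first, ring B last; C4, C5, C9, C10 and the exocyclic alkene all follow from the single oxirane stereocentre C3.
3. Enabling feature: trans-fused rings A/B with the oxygen on C3 next to quaternary C4, the angular methyl on C10 and the C8=C17 methylene flanked by C9 are the footprint of an oxidopolyprene cyclisation; a CH2SiMe3 group on C8 (lost in the step) fixes the alkene position, and the only other alkene (C13=C14 of the butenolide) is electron-poor and inert to cations.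
4. 16 ⇐ alkylborane of oxirane diene 7 (from geranyl acetate; Sharpless epoxidation sets C3 and C4) + gem-dibromoalkene 13 (from 4-bromofuranone) + a Me3SiCH2 unit, joined by two stereospecific Pd couplings at C8.
5. Ring order: butenolide (bought with 9), oxirane (temporary), ring A, ring B.

Key step: step 12

Remark: labdane numbering is used (ring A = C1–C5 and C10; ring B = C5–C10; C11–C16 = side chain and butenolide; C17 = exocyclic CH2; C18 = CH2O on C4).

**Route**

Step 1
Reactants: 1 geranyl acetate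
Product: 2 (2E,6E)-8-hydroxy-3,7-dimethylocta-2,6-dien-1-yl acetate
Conditions: SeO2 (cat.), t-BuOOH, salicylic acid (cat.), CH2Cl2, rt
Reagents that add atoms: tert-butyl hydroperoxide CC(C)(C)OO
Why: Catalytic SeO2 allylic oxidation (ene reaction followed by [2,3]-sigmatropic shift) should attack the electron-rich terminal trisubstituted alkene at its E methyl group and spare the acetate-deactivated alkene, giving the E allylic alcohol that later places the CH2O group equatorial on C4.

Step 2
Reactants: 2 (2E,6E)-8-hydroxy-3,7-dimethylocta-2,6-dien-1-yl acetate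
Product: 3 (2E)-5-[(2R,3R)-3-(hydroxymethyl)-3-methyloxiran-2-yl]-3-methylpent-2-en-1-yl acetate
Conditions: Ti(OiPr)4 (cat.), D-(−)-diethyl tartrate (cat.), t-BuOOH, 4 Å molecular sieves, CH2Cl2, −20 °C
Reagents that add atoms: tert-butyl hydroperoxide CC(C)(C)OO
Why: Sharpless asymmetric epoxidation acts only on the alkene of the free allylic alcohol, and the D-(−)-tartrate ligand should deliver oxygen to the face that gives the (2R,3R)-oxirane (reagent control), the trans arrangement of chain and CH2OH being inherited from the E alkene; this sets C3 and the relative configuration at C4.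

Step 3
Reactants: 3 (2E)-5-[(2R,3R)-3-(hydroxymethyl)-3-methyloxiran-2-yl]-3-methylpent-2-en-1-yl acetate
Product: 4 (2E)-5-[(2R,3R)-3-({[tert-butyl(dimethyl)silyl]oxy}methyl)-3-methyloxiran-2-yl]-3-methylpent-2-en-1-yl acetate
Conditions: TBSCl, imidazole, DMF, 0 °C to rt
Reagents that add atoms: tert-butyldimethylsilyl chloride CC(C)(C)[Si](C)(C)Cl
Why: Standard silylation of a primary alcohol gives a non-participating ether that should survive base, Pd couplings and the Lewis acid of the key step and be removable with fluoride at the end.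

Step 4
Reactants: 4 (2E)-5-[(2R,3R)-3-({[tert-butyl(dimethyl)silyl]oxy}methyl)-3-methyloxiran-2-yl]-3-methylpent-2-en-1-yl acetate
Product: 5 (2E)-5-[(2R,3R)-3-({[tert-butyl(dimethyl)silyl]oxy}methyl)-3-methyloxiran-2-yl]-3-methylpent-2-en-1-ol
Conditions: K2CO3, MeOH, 0 °C to rt
Reagents that add atoms: none
Why: Base-catalysed transesterification (methanolysis) removes the acetate without touching the trisubstituted oxirane or the silyl ether.

Step 5
Reactants: 5 (2E)-5-[(2R,3R)-3-({[tert-butyl(dimethyl)silyl]oxy}methyl)-3-methyloxiran-2-yl]-3-methylpent-2-en-1-ol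
Product: 6 (2E)-5-[(2R,3R)-3-({[tert-butyl(dimethyl)silyl]oxy}methyl)-3-methyloxiran-2-yl]-3-methylpent-2-enal
Conditions: MnO2, CH2Cl2, rt
Reagents that add atoms: none
Why: MnO2 oxidation is selective for allylic alcohols, is neutral toward the oxirane and should keep the E geometry of the enal.

Step 6
Reactants: 6 (2E)-5-[(2R,3R)-3-({[tert-butyl(dimethyl)silyl]oxy}methyl)-3-methyloxiran-2-yl]-3-methylpent-2-enal
Product: 7 tert-butyl(dimethyl){[(2R,3R)-2-methyl-3-[(3E)-3-methylhexa-3,5-dien-1-yl]oxiran-2-yl]methoxy}silane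
Conditions: Ph3PCH3Br, n-BuLi, THF, −78 °C to 0 °C
Reagents that add atoms: methyltriphenylphosphonium bromide C[P+](c1ccccc1)(c1ccccc1)c1ccccc1.[Br-]
Why: Wittig methylenation of the enal gives the terminal diene (the future C6 and C7) under conditions that a trisubstituted oxirane tolerates.

Step 7
Reactants: 8 acrolein diethyl acetal; 9 4-bromofuran-2(5H)-one
Product: 11 4-(3,3-diethoxypropyl)furan-2(5H)-one, via B-(3,3-diethoxypropyl)-9-BBN 10 (not isolated)
Conditions: 9-BBN, THF, 0 °C to rt; then 9, Pd(dppf)Cl2 (cat.), K3PO4 (aq), THF/DMF, 50 °C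
Reagents that add atoms: none
Why: Anti-Markovnikov hydroboration followed by B-alkyl Suzuki–Miyaura coupling with the vinylogous acyl bromide attaches the C9–C11–C12 chain to C13 of the ready-made butenolide ring.

Step 8
Reactants: 11 4-(3,3-diethoxypropyl)furan-2(5H)-one
Product: 12 3-(5-oxo-2,5-dihydrofuran-3-yl)propanal
Conditions: 1 M HCl (aq), THF, rt
Reagents that add atoms: water O
Why: Acid-catalysed acetal hydrolysis unmasks the aldehyde, and the butenolide is stable to dilute acid.

Step 9
Reactants: 12 3-(5-oxo-2,5-dihydrofuran-3-yl)propanal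
Product: 13 4-(4,4-dibromobut-3-en-1-yl)furan-2(5H)-one
Conditions: CBr4, PPh3, CH2Cl2, 0 °C
Reagents that add atoms: carbon tetrabromide BrC(Br)(Br)Br
Why: Ramirez dibromo-olefination (first stage of the Corey–Fuchs sequence) turns the aldehyde carbon into C9 and adds C8 as a CBr2 group whose two C–Br bonds can be addressed one after the other.

Step 10
Reactants: 7 tert-butyl(dimethyl){[(2R,3R)-2-methyl-3-[(3E)-3-methylhexa-3,5-dien-1-yl]oxiran-2-yl]methoxy}silane; 13 4-(4,4-dibromobut-3-en-1-yl)furan-2(5H)-one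
Product: 15 4-[(3Z,7E)-4-bromo-10-[(2R,3R)-3-({[tert-butyl(dimethyl)silyl]oxy}methyl)-3-methyloxiran-2-yl]-8-methyldeca-3,7-dien-1-yl]furan-2(5H)-one, via alkylborane 14 (not isolated)
Conditions: 9-BBN, THF, 0 °C to rt; then 13, Pd2(dba)3 (cat.), Xantphos, K3PO4 (aq), THF, rt to 50 °C
Reagents that add atoms: none
Why: 9-BBN should add to the terminal CH2 of the diene only, and in the B-alkyl Suzuki–Miyaura coupling the C–Br bond trans to the chain of the gem-dibromoalkene undergoes oxidative addition first, so monoalkylation should give the Z bromoalkene with C7 trans to C11.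

Step 11
Reactants: 15 4-[(3Z,7E)-4-bromo-10-[(2R,3R)-3-({[tert-butyl(dimethyl)silyl]oxy}methyl)-3-methyloxiran-2-yl]-8-methyldeca-3,7-dien-1-yl]furan-2(5H)-one
Product: 16 4-[(3Z,7E)-10-[(2R,3R)-3-({[tert-butyl(dimethyl)silyl]oxy}methyl)-3-methyloxiran-2-yl]-8-methyl-4-[(trimethylsilyl)methyl]deca-3,7-dien-1-yl]furan-2(5H)-one
Conditions: Me3SiCH2MgCl, ZnCl2, THF, 0 °C (gives Me3SiCH2ZnCl); then 15, Pd(t-Bu3P)2 (cat.), THF/NMP, rt
Reagents that add atoms: (trimethylsilyl)methylmagnesium chloride C[Si](C)(C)C[Mg]Cl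
Why: Negishi cross-coupling proceeds with retention at the alkenyl carbon, so CH2SiMe3 ends up cis to C11 (Z allylsilane), and the zinc reagent is chosen over the Grignard reagent to spare the butenolide and the oxirane.

Step 12
Reactants: 16 4-[(3Z,7E)-10-[(2R,3R)-3-({[tert-butyl(dimethyl)silyl]oxy}methyl)-3-methyloxiran-2-yl]-8-methyl-4-[(trimethylsilyl)methyl]deca-3,7-dien-1-yl]furan-2(5H)-one
Product: 17 4-{2-[(1R,4aS,5S,6R,8aS)-5-({[tert-butyl(dimethyl)silyl]oxy}methyl)-6-hydroxy-5,8a-dimethyl-2-methylidenedecahydronaphthalen-1-yl]ethyl}furan-2(5H)-one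
Conditions: MeAlCl2 (3 equiv), CH2Cl2 (high dilution), −78 °C; then Et3N/MeOH, aqueous citric acid work-up
Reagents that add atoms: none
Why: MeAlCl2 binds the oxirane oxygen, the C4–O bond ionises with backside participation of the C5=C10 alkene (C4–C5 bond, ring A), the tertiary cation at C10 is captured by C9 of the allylsilane (C9–C10 bond, ring B, closed last), and the β-silyl cation at C8 loses the silyl group to give only the exocyclic C8=C17 alkene. The closest known reaction type is the Lewis acid-promoted, epoxide-initiated and allylsilane-terminated cation–olefin bicyclisation of oxidopolyprenes (biomimetic polyene cyclisation). Both rings close in the 6-endo-trig mode through chair-like transition states (chair–chair fold). C3 keeps its configuration because its C–O bond is not broken, C4 is set by inversion at the oxirane carbon so that the E-derived CH2OSi group becomes equatorial, C5 and C10 are set trans by anti addition across the E C5=C10 alkene, and C9 is set by the Z allylsilane geometry (C11 trans to C7, hence equatorial); the absolute sense of the fold is dictated by the R-configured C3, whose oxygen takes the equatorial position. The step needs alkene-assisted opening at the tertiary oxirane carbon to outrun hydride shift and ether formation and needs a regiocontrolled termination; this is secured by the nucleophilic trisubstituted alkenes, the proton-scavenging MeAlCl2 at −78 °C, the non-participating silyl ether and the β-silicon effect, while the electron-poor butenolide alkene stays out and only ties up one equivalent of Lewis acid.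

Step 13
Reactants: 17 4-{2-[(1R,4aS,5S,6R,8aS)-5-({[tert-butyl(dimethyl)silyl]oxy}methyl)-6-hydroxy-5,8a-dimethyl-2-methylidenedecahydronaphthalen-1-yl]ethyl}furan-2(5H)-one; 18 angelic acid
Product: 20 (1S,2R,4aS,5R,8aS)-1-({[tert-butyl(dimethyl)silyl]oxy}methyl)-1,4a-dimethyl-6-methylidene-5-[2-(5-oxo-2,5-dihydrofuran-3-yl)ethyl]decahydronaphthalen-2-yl (2Z)-2-methylbut-2-enoate, via angelic 2,4,6-trichlorobenzoic anhydride 19 (not isolated)
Conditions: 18, 2,4,6-trichlorobenzoyl chloride, Et3N, toluene, rt; then 17, toluene, 75 °C (no DMAP)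
Reagents that add atoms: none
Why: Yamaguchi-type mixed-anhydride esterification run thermally without a nucleophilic catalyst should acylate the equatorial C3 hydroxyl at the less hindered angeloyl carbonyl while avoiding the addition–elimination pathway that isomerises angelate to tiglate.

Step 14
Reactants: 20 (1S,2R,4aS,5R,8aS)-1-({[tert-butyl(dimethyl)silyl]oxy}methyl)-1,4a-dimethyl-6-methylidene-5-[2-(5-oxo-2,5-dihydrofuran-3-yl)ethyl]decahydronaphthalen-2-yl (2Z)-2-methylbut-2-enoate
Product: 21 (1S,2R,4aS,5R,8aS)-1-(hydroxymethyl)-1,4a-dimethyl-6-methylidene-5-[2-(5-oxo-2,5-dihydrofuran-3-yl)ethyl]decahydronaphthalen-2-yl (2Z)-2-methylbut-2-enoate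
Conditions: HF·pyridine, pyridine/THF, 0 °C to rt
Reagents that add atoms: none
Why: Fluoride-mediated desilylation under buffered, weakly acidic conditions should free the primary alcohol without acyl migration from O3, angelate isomerisation or damage to the butenolide and the exocyclic alkene.

**Compound list**
1 | geranyl acetate | CC(=O)OC/C=C(\C)CCC=C(C)C | starting material
2 | (2E,6E)-8-hydroxy-3,7-dimethylocta-2,6-dien-1-yl acetate | CC(=O)OC/C=C(\C)CC/C=C(\C)CO | intermediate
3 | (2E)-5-[(2R,3R)-3-(hydroxymethyl)-3-methyloxiran-2-yl]-3-methylpent-2-en-1-yl acetate | CC(=O)OC/C=C(\C)CC[C@H]1O[C@]1(C)CO | intermediate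
4 | (2E)-5-[(2R,3R)-3-({[tert-butyl(dimethyl)silyl]oxy}methyl)-3-methyloxiran-2-yl]-3-methylpent-2-en-1-yl acetate | CC(=O)OC/C=C(\C)CC[C@H]1O[C@]1(C)CO[Si](C)(C)C(C)(C)C | intermediate
5 | (2E)-5-[(2R,3R)-3-({[tert-butyl(dimethyl)silyl]oxy}methyl)-3-methyloxiran-2-yl]-3-methylpent-2-en-1-ol | OC/C=C(\C)CC[C@H]1O[C@]1(C)CO[Si](C)(C)C(C)(C)C | intermediate
6 | (2E)-5-[(2R,3R)-3-({[tert-butyl(dimethyl)silyl]oxy}methyl)-3-methyloxiran-2-yl]-3-methylpent-2-enal | O=C/C=C(\C)CC[C@H]1O[C@]1(C)CO[Si](C)(C)C(C)(C)C | intermediate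
7 | tert-butyl(dimethyl){[(2R,3R)-2-methyl-3-[(3E)-3-methylhexa-3,5-dien-1-yl]oxiran-2-yl]methoxy}silane | C=C/C=C(\C)CC[C@H]1O[C@]1(C)CO[Si](C)(C)C(C)(C)C | intermediate
8 | acrolein diethyl acetal (3,3-diethoxyprop-1-ene) | C=CC(OCC)OCC | starting material
9 | 4-bromofuran-2(5H)-one | O=C1C=C(Br)CO1 | starting material
10 | B-(3,3-diethoxypropyl)-9-borabicyclo[3.3.1]nonane | CCOC(OCC)CCB1C2CCCC1CCC2 | intermediate (not isolated)
11 | 4-(3,3-diethoxypropyl)furan-2(5H)-one | CCOC(OCC)CCC1=CC(=O)OC1 | intermediate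
12 | 3-(5-oxo-2,5-dihydrofuran-3-yl)propanal | O=CCCC1=CC(=O)OC1 | intermediate
13 | 4-(4,4-dibromobut-3-en-1-yl)furan-2(5H)-one | BrC(Br)=CCCC1=CC(=O)OC1 | intermediate
14 | 9-[(3E)-6-[(2R,3R)-3-({[tert-butyl(dimethyl)silyl]oxy}methyl)-3-methyloxiran-2-yl]-4-methylhex-3-en-1-yl]-9-borabicyclo[3.3.1]nonane | C1CCC2CCCC1B2CC/C=C(\C)CC[C@H]1O[C@]1(C)CO[Si](C)(C)C(C)(C)C | intermediate (not isolated)
15 | 4-[(3Z,7E)-4-bromo-10-[(2R,3R)-3-({[tert-butyl(dimethyl)silyl]oxy}methyl)-3-methyloxiran-2-yl]-8-methyldeca-3,7-dien-1-yl]furan-2(5H)-one | O=C1C=C(CC/C=C(\Br)CC/C=C(\C)CC[C@H]2O[C@]2(C)CO[Si](C)(C)C(C)(C)C)CO1 | intermediate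
16 | 4-[(3Z,7E)-10-[(2R,3R)-3-({[tert-butyl(dimethyl)silyl]oxy}methyl)-3-methyloxiran-2-yl]-8-methyl-4-[(trimethylsilyl)methyl]deca-3,7-dien-1-yl]furan-2(5H)-one | O=C1C=C(CC/C=C(\C[Si](C)(C)C)CC/C=C(\C)CC[C@H]2O[C@]2(C)CO[Si](C)(C)C(C)(C)C)CO1 | intermediate
17 | 4-{2-[(1R,4aS,5S,6R,8aS)-5-({[tert-butyl(dimethyl)silyl]oxy}methyl)-6-hydroxy-5,8a-dimethyl-2-methylidenedecahydronaphthalen-1-yl]ethyl}furan-2(5H)-one | C=C1CC[C@H]2[C@@](C)(CC[C@@H](O)[C@]2(C)CO[Si](C)(C)C(C)(C)C)[C@@H]1CCC1=CC(=O)OC1 | intermediate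
18 | angelic acid ((2Z)-2-methylbut-2-enoic acid) | C/C=C(/C)C(=O)O | starting material
19 | angelic 2,4,6-trichlorobenzoic anhydride | C/C=C(/C)C(=O)OC(=O)c1c(Cl)cc(Cl)cc1Cl | intermediate (not isolated)
20 | (1S,2R,4aS,5R,8aS)-1-({[tert-butyl(dimethyl)silyl]oxy}methyl)-1,4a-dimethyl-6-methylidene-5-[2-(5-oxo-2,5-dihydrofuran-3-yl)ethyl]decahydronaphthalen-2-yl (2Z)-2-methylbut-2-enoate | C=C1CC[C@H]2[C@@](C)(CC[C@@H](OC(=O)/C(C)=C\C)[C@]2(C)CO[Si](C)(C)C(C)(C)C)[C@@H]1CCC1=CC(=O)OC1 | intermediate
21 | (1S,2R,4aS,5R,8aS)-1-(hydroxymethyl)-1,4a-dimethyl-6-methylidene-5-[2-(5-oxo-2,5-dihydrofuran-3-yl)ethyl]decahydronaphthalen-2-yl (2Z)-2-methylbut-2-enoate (CNP0292066.2) | C=C1CC[C@H]2[C@@](C)(CC[C@@H](OC(=O)/C(C)=C\C)[C@]2(C)CO)[C@@H]1CCC1=CC(=O)OC1 | target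

**Step count and risks**

Total step count: 14. Longest linear sequence: 11 steps (steps 1–6, then 10–14); the butenolide branch (steps 7–9) joins at step 10.

Steps most likely to fail:

Step 12 (key cyclisation). The CH2OSi group withdraws electron density from C4, so the activated oxirane may rearrange by 1,2-hydride shift, be opened without alkene participation, or the cascade may stop after ring A or be intercepted by the oxirane oxygen. Fallback (radical instead of cationic cascade), setting out from 15 and rejoining at 17: Negishi methylation of 15 (MeZnCl, Pd(t-Bu3P)2, THF) should give with retention the methyl-terminated oxirane 4-[(3E,7E)-10-[(2R,3R)-3-({[tert-butyl(dimethyl)silyl]oxy}methyl)-3-methyloxiran-2-yl]-4,8-dimethyldeca-3,7-dien-1-yl]furan-2(5H)-one F1. Treatment of F1 with Cp2TiCl (trivalent titanium, generated from Cp2TiCl2 and Mn dust, THF, rt) opens the oxirane homolytically at C4; the carbon radical closes ring A and then ring B by 6-endo additions, and the tertiary C8 radical is trapped by a second Cp2TiCl and loses a hydrogen from the C17 methyl group to give the exocyclic alkene. Acidic aqueous work-up then delivers 17. In this variant C4 is set by the chair preference of the larger CH2OSi group for the equatorial position, not by inversion.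

Step 10 (diene hydroboration and mono-selective coupling). Hydroboration of the conjugated diene may not be clean at the terminal carbon, and the coupling may not stop after the trans C–Br bond (second coupling, erosion of alkene geometry, or elimination to an alkyne under the basic aqueous conditions). Fallback (isolated organozinc instead of in situ borane), setting out from 7 and rejoining at 15: hydroboration–oxidation (9-BBN, THF; then NaBO3, H2O) gives (3E)-6-[(2R,3R)-3-({[tert-butyl(dimethyl)silyl]oxy}methyl)-3-methyloxiran-2-yl]-4-methylhex-3-en-1-ol F2, which can be purified from regioisomers. Iodination (I2, PPh3, imidazole, CH2Cl2) gives tert-butyl({(2R,3R)-3-[(3E)-6-iodo-3-methylhex-3-en-1-yl]-2-methyloxiran-2-yl}methoxy)dimethylsilane F3, and zinc insertion (Zn dust, LiCl, THF) gives the alkylzinc iodide [(3E)-6-[(2R,3R)-3-({[tert-butyl(dimethyl)silyl]oxy}methyl)-3-methyloxiran-2-yl]-4-methylhex-3-en-1-yl]zinc iodide F4. F4 is then used in the base-free, trans-selective Negishi monoalkylation of 13 (Pd(DPEphos)Cl2, THF, rt) to give 15.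

Step 13 (angeloylation). Acylation of the hindered C3 hydroxyl (next to quaternary C4) may be slow, and prolonged heating may isomerise the angeloyl donor so that the tiglate forms. Fallback (build the Z alkene on the oxygen instead of transferring it), setting out from 17 and rejoining at 20: esterification of 17 with 2-(diphenoxyphosphoryl)propanoic acid (EDC·HCl, DMAP, CH2Cl2) gives the phosphonate ester (1S,2R,4aS,5R,8aS)-1-({[tert-butyl(dimethyl)silyl]oxy}methyl)-1,4a-dimethyl-6-methylidene-5-[2-(5-oxo-2,5-dihydrofuran-3-yl)ethyl]decahydronaphthalen-2-yl 2-(diphenoxyphosphoryl)propanoate F5 (mixture of epimers at the phosphonate carbon). A Z-selective Horner–Wadsworth–Emmons olefination of F5 with acetaldehyde (diaryl phosphonate, Ando variant; NaI, DBU, THF, −78 °C to 0 °C) should then give the angelate 20.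

Further compounds
F1 | step 12 | 4-[(3E,7E)-10-[(2R,3R)-3-({[tert-butyl(dimethyl)silyl]oxy}methyl)-3-methyloxiran-2-yl]-4,8-dimethyldeca-3,7-dien-1-yl]furan-2(5H)-one | O=C1C=C(CC/C=C(\C)CC/C=C(\C)CC[C@H]2O[C@]2(C)CO[Si](C)(C)C(C)(C)C)CO1
F2 | step 10 | (3E)-6-[(2R,3R)-3-({[tert-butyl(dimethyl)silyl]oxy}methyl)-3-methyloxiran-2-yl]-4-methylhex-3-en-1-ol | OCC/C=C(\C)CC[C@H]1O[C@]1(C)CO[Si](C)(C)C(C)(C)C
F3 | step 10 | tert-butyl({(2R,3R)-3-[(3E)-6-iodo-3-methylhex-3-en-1-yl]-2-methyloxiran-2-yl}methoxy)dimethylsilane | ICC/C=C(\C)CC[C@H]1O[C@]1(C)CO[Si](C)(C)C(C)(C)C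
F4 | step 10 | [(3E)-6-[(2R,3R)-3-({[tert-butyl(dimethyl)silyl]oxy}methyl)-3-methyloxiran-2-yl]-4-methylhex-3-en-1-yl]zinc iodide | I[Zn]CC/C=C(\C)CC[C@H]1O[C@]1(C)CO[Si](C)(C)C(C)(C)C
F5 | step 13 | (1S,2R,4aS,5R,8aS)-1-({[tert-butyl(dimethyl)silyl]oxy}methyl)-1,4a-dimethyl-6-methylidene-5-[2-(5-oxo-2,5-dihydrofuran-3-yl)ethyl]decahydronaphthalen-2-yl 2-(diphenoxyphosphoryl)propanoate | C=C1CC[C@H]2[C@@](C)(CC[C@@H](OC(=O)C(C)P(=O)(Oc3ccccc3)Oc3ccccc3)[C@]2(C)CO[Si](C)(C)C(C)(C)C)[C@@H]1CCC1=CC(=O)OC1
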